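The vessel is a closed, stirred flask in which substrate leaves by several exits while a scavenger removes the weak acid that two of them make.

    substrate + weak acid ⇌ idle adduct, settled at all times (K1 = 35 L mol⁻¹)
    substrate → weak acid + product (k2 = 0.0054 min⁻¹)
    weak acid + scavenger → scavenged by-product (k3 = 6.9 L mol⁻¹ min⁻¹)
    crystals ⇌ product, rate k4*(cs4 - [product]) while solid is left; crystals form when [product] > cs4 (cs4 = 1.2 mM, k4 = 1.9 min⁻¹)
    substrate + acid → weak acid + acid + product (k5 = 100 L mol⁻¹ min⁻¹)
    weak acid ⇌ conjugate base + acid, settled at all times (K6 = 2.0 × 10⁻⁶ M)
    substrate ⇌ dormant form (K7 = 0.63, k7 = 0.010 min⁻¹)

substrate 0.10 M; acid 0.300 mM; scavenger 1.50 equiv; time 30 min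

- part of the substrate that has reacted at 30 min
- pH of the solution at 30 min

- acid is the free proton; pH is minus the decimal logarithm of its molar concentration
- for product the crystals are counted in
- for weak acid the idle adduct is counted in
- as a solid, counted per litre of solution: crystals
- what has gone from substrate into another species counts as reacted, even if it can come back
- run time (flask): 30 min

I kept a ledger of the substrate, the limiting reagent, because the scavenger stood at 1.50 equiv. I turned each exit into a time at the charged amounts.

1. The acid-carried conversion gives its acid back, so I held acid at its charge and treated this exit as pseudo-first-order. Its half-life of 23 min made it the fastest exit.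

2. The slip into the dormant form, forward direction alone, had a half-life of 69 min. What slips counts as reacted.

3. The uncatalysed conversion had a half-life of 128 min.

4. I added the three first-order constants into the drain 0.0454 min⁻¹, the fraction of the free substrate leaving per minute with acid at its charge and the return from the dormant form not counted.

5. The drain split into 66.1 % acid-carried, 22.0 % dormant and 11.9 % uncatalysed.

6. At 30 min I closed the books. My ledger left substrate 25.6 % of the charge and booked 74.4 % as reacted. Of the charge, it booked 58.0 % to product and 16.4 % to the dormant form.

I booked no return from the dormant form, so I read my figure as high.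

The forecast gave 72 % (68 % to 76 %) and pH 3.5 (3.48 to 3.52), on the ground that “The free proton barely moves”. My figure lay above its centre but inside its range.

The flask gave 72.1 % reacted and pH 3.51. Its product, crystals counted, stood at 58.4 % of the charge at 30.0 min, beside the 58.0 % I had booked. For the neighbour charged with 1.2 × 10⁻⁴ M of acid, I reckoned the drain at that charge as 0.0274 min⁻¹ against 0.0454 min⁻¹, so the same ledger booked 56.0 % reacted, and that neighbour flask gave 55.3 %.

(The constants stand for no real mixture; the rest is arithmetic.)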